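**Strategy.** The eleven-membered carbocycle (ring atoms C1–C11) is opened at its C6=C7 enal double bond. That bond is the aldol condensation product of two aldehydes: C6, whose α-carbon C5 is neopentyl because it sits next to quaternary C4, and C12, whose α-carbon C7 is an unhindered methylene. One amine-salt-mediated macro-condensation should therefore close the ring, install the trisubstituted E-enal and give the target with no later step. Its substrate is an open-chain dialdehyde that already holds the C2=C3 Z-alkene, the C1 senecioate, the C10–C11 epoxide, quaternary C4 and the free tertiary alcohol. It is built from an alkyne fragment (C2–C6) and an epoxy aldehyde fragment (C1, C7–C12).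

Key step: step 19

Numbering: ring carbons C1 (CH–O-senecioyl), C2=C3, C4 (quaternary), C5, C6=C7, C8, C9, C10 and C11 (epoxide; methyl on C11; C11 bonded to C1). C12 is the formyl carbon on C7. The same numbers are used for the open-chain intermediates.

Assumption: in step 2 the lactone enolate is taken to show the facial preference known for cyclic ketone and lactam enolates with PHOX ligands, hence the (R)-ligand; if the sense is opposite, the (S)-ligand is used.

Remark: the CIP label of C11 (oxirane C2 in the names) is S while C1 carries a free OH and R once C1 is acylated or a carbonyl; the centre itself is not touched after step 9.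

Design point: the two future aldehyde carbons are carried as different silyl ethers (C6–O–TBDPS, C12–O–TBS). This costs no step, both are removed in one fluoride operation, and the termini can still be addressed one at a time. The dialdehyde is made and used without storage.

Step 1
Reactants: 1 3-methyloxolan-2-one (α-methyl-γ-butyrolactone, racemic); 2 allyl chloroformate
Product: 4 prop-2-en-1-yl 3-methyl-2-oxooxolane-3-carboxylate (racemic), via lithium enolate 3 (not isolated)
Conditions: LiN(i-Pr)2, THF, −78 °C; then 2, −78 °C to 0 °C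
Reagents that add atoms: allyl chloroformate (2), C=CCOC(=O)Cl
Why: Claisen-type C-acylation of the lithium lactone enolate gives the quaternary allyl β-oxo ester; this stereocentre is racemic and is erased in step 2.

Step 2
Reactants: 4 prop-2-en-1-yl 3-methyl-2-oxooxolane-3-carboxylate
Product: 5 (3S)-3-methyl-3-(prop-2-en-1-yl)oxolan-2-one
Conditions: Pd2(dba)3 (2.5 mol%), (R)-(CF3)3-t-BuPHOX (6 mol%), toluene, 40 °C
Reagents that add atoms: none
Why: Decarboxylative asymmetric allylic alkylation (Tsuji–Trost type): zerovalent palladium ionises the allyl ester, CO2 is lost, and the chiral P,N-ligand directs recombination of the prochiral lactone enolate with the π-allyl unit, which should set C4 as S.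

Step 3
Reactants: 5 (3S)-3-methyl-3-(prop-2-en-1-yl)oxolan-2-one
Product: 6 (3S)-3-methyl-3-(prop-2-en-1-yl)oxolan-2-ol (lactol, both C2 epimers)
Conditions: i-Bu2AlH (1.1 equiv), CH2Cl2, −78 °C
Reagents that add atoms: none
Why: Partial hydride reduction of a lactone stops at the aluminium hemiacetal at low temperature and gives the lactol on work-up; C4 is not involved.

Step 4
Reactants: 6 (3S)-3-methyl-3-(prop-2-en-1-yl)oxolan-2-ol; 7 dimethyl (1-diazo-2-oxopropyl)phosphonate
Product: 8 (3S)-3-ethynyl-3-methylhex-5-en-1-ol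
Conditions: 7, K2CO3, MeOH, 0 °C to rt
Reagents that add atoms: dimethyl (1-diazo-2-oxopropyl)phosphonate (7), CC(=O)C(=[N+]=[N-])P(=O)(OC)OC
Why: Seyferth–Gilbert homologation in the Ohira–Bestmann variant: the lactol opens to a hydroxy aldehyde that cannot enolise (quaternary α-carbon) and is converted into the terminal alkyne, the added carbon being C2.

Step 5
Reactants: 8 (3S)-3-ethynyl-3-methylhex-5-en-1-ol
Product: 9 tert-butyl{[(3S)-3-ethynyl-3-methylhex-5-en-1-yl]oxy}diphenylsilane
Conditions: TBDPSCl, imidazole, CH2Cl2, rt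
Reagents that add atoms: tert-butyl(chloro)diphenylsilane, CC(C)(C)[Si](Cl)(c1ccccc1)c1ccccc1
Why: Standard silylation of a primary alcohol; TBDPS is chosen so that the C6 oxygen differs from the TBS-protected C12 oxygen.

Step 6
Reactants: 10 pentane-1,5-diol
Product: 11 5-[(tert-butyldimethylsilyl)oxy]pentan-1-ol
Conditions: NaH (1 equiv), THF, rt; then TBSCl (1 equiv)
Reagents that add atoms: tert-butyl(chloro)dimethylsilane, CC(C)(C)[Si](C)(C)Cl
Why: Monosilylation of a symmetrical diol through its sparingly soluble monosodium alkoxide should favour the mono-ether.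

Step 7
Reactants: 11 5-[(tert-butyldimethylsilyl)oxy]pentan-1-ol; 12 ethyl 2-(triphenyl-λ5-phosphanylidene)propanoate
Product: 14 ethyl (2E)-7-[(tert-butyldimethylsilyl)oxy]-2-methylhept-2-enoate, via silyloxy aldehyde 13 (not isolated)
Conditions: TEMPO (10 mol%), PhI(OAc)2, CH2Cl2, rt; then 12, rt
Reagents that add atoms: ethyl 2-(triphenyl-λ5-phosphanylidene)propanoate (12), CCOC(=O)C(C)=P(c1ccccc1)(c1ccccc1)c1ccccc1
Why: One-pot oxoammonium oxidation and Wittig olefination; the stabilised ylide should give the trisubstituted E-enoate and adds C11, its methyl and C1.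

Step 8
Reactants: 14 ethyl (2E)-7-[(tert-butyldimethylsilyl)oxy]-2-methylhept-2-enoate
Product: 15 (2E)-7-[(tert-butyldimethylsilyl)oxy]-2-methylhept-2-en-1-ol
Conditions: i-Bu2AlH (2.2 equiv), CH2Cl2, −78 °C
Reagents that add atoms: none
Why: 1,2-Reduction of the conjugated ester to the allylic alcohol with an aluminium hydride.

Step 9
Reactants: 15 (2E)-7-[(tert-butyldimethylsilyl)oxy]-2-methylhept-2-en-1-ol
Product: 16 [(2S,3S)-3-{4-[(tert-butyldimethylsilyl)oxy]butyl}-2-methyloxiran-2-yl]methanol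
Conditions: Ti(O-i-Pr)4 (10 mol%), L-(+)-diethyl tartrate (12 mol%), t-BuOOH, 4 Å molecular sieves, CH2Cl2, −20 °C
Reagents that add atoms: tert-butyl hydroperoxide, CC(C)(C)OO
Why: Sharpless asymmetric epoxidation: the L-(+)-tartrate complex delivers oxygen to the face that gives the (2S,3S)-epoxide, setting C10 and C11, and the trans arrangement follows from the E-alkene.

Step 10
Reactants: 16 [(2S,3S)-3-{4-[(tert-butyldimethylsilyl)oxy]butyl}-2-methyloxiran-2-yl]methanol
Product: 17 (2R,3S)-3-{4-[(tert-butyldimethylsilyl)oxy]butyl}-2-methyloxirane-2-carbaldehyde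
Conditions: TEMPO (10 mol%), PhI(OAc)2, CH2Cl2, rt
Reagents that add atoms: none
Why: Oxoammonium oxidation of the primary epoxy alcohol; the aldehyde has no α-hydrogen and cannot epimerise.

Step 11
Reactants: 9 tert-butyl{[(3S)-3-ethynyl-3-methylhex-5-en-1-yl]oxy}diphenylsilane; 17 (2R,3S)-3-{4-[(tert-butyldimethylsilyl)oxy]butyl}-2-methyloxirane-2-carbaldehyde
Product: 19 (4S)-1-[(2S,3S)-3-{4-[(tert-butyldimethylsilyl)oxy]butyl}-2-methyloxiran-2-yl]-4-{2-[(tert-butyldiphenylsilyl)oxy]ethyl}-4-methylhept-6-en-2-yn-1-ol (both C1 epimers), via lithium acetylide 18 (not isolated)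
Conditions: n-BuLi, THF, −78 °C; then 17, −78 °C; aqueous NH4Cl
Reagents that add atoms: none
Why: 1,2-Addition of a lithium acetylide to the aldehyde forms the C1–C2 bond; facial control is not needed because C1 is reset in steps 12 and 13.

Step 12
Reactants: 19 propargylic alcohols (C1 epimers)
Product: 20 (4S)-1-[(2R,3S)-3-{4-[(tert-butyldimethylsilyl)oxy]butyl}-2-methyloxiran-2-yl]-4-{2-[(tert-butyldiphenylsilyl)oxy]ethyl}-4-methylhept-6-en-2-yn-1-one
Conditions: Dess–Martin periodinane, NaHCO3, CH2Cl2, 0 °C to rt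
Reagents that add atoms: none
Why: Dess–Martin oxidation converges both C1 epimers on one epoxy ynone under buffered conditions that spare the epoxide and silyl ethers.

Step 13
Reactants: 20 epoxy ynone
Product: 21 (1R,4S)-1-[(2S,3S)-3-{4-[(tert-butyldimethylsilyl)oxy]butyl}-2-methyloxiran-2-yl]-4-{2-[(tert-butyldiphenylsilyl)oxy]ethyl}-4-methylhept-6-en-2-yn-1-ol
Conditions: Ru[(S,S)-TsNCH(Ph)CH(Ph)NH](η6-p-cymene) (3 mol%), i-PrOH, rt
Reagents that add atoms: none
Why: Noyori asymmetric transfer hydrogenation of an ynone: with the alkynyl group in the place of the aryl group of the usual model, the (S,S)-catalyst should deliver hydride to the face that gives 1R, so C1 is set by the catalyst and not by the neighbouring epoxide.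

Step 14
Reactants: 21 (1R)-propargylic alcohol
Product: 22 (1R,2Z,4S)-1-[(2S,3S)-3-{4-[(tert-butyldimethylsilyl)oxy]butyl}-2-methyloxiran-2-yl]-4-{2-[(tert-butyldiphenylsilyl)oxy]ethyl}-4-methylhepta-2,6-dien-1-ol
Conditions: H2 (1 atm), Pd/CaCO3 poisoned with Pb(OAc)2, quinoline, EtOAc, rt, stopped at one equivalent of H2
Reagents that add atoms: none
Why: Lindlar semihydrogenation adds hydrogen syn to the alkyne and gives the C2=C3 Z-alkene; the poisoned catalyst should leave the terminal alkene and the epoxide untouched.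

Step 15
Reactants: 22 (Z)-allylic alcohol; 23 3-methylbut-2-enoic acid
Product: 24 (1R,2Z,4S)-1-[(2R,3S)-3-{4-[(tert-butyldimethylsilyl)oxy]butyl}-2-methyloxiran-2-yl]-4-{2-[(tert-butyldiphenylsilyl)oxy]ethyl}-4-methylhepta-2,6-dien-1-yl 3-methylbut-2-enoate
Conditions: 23, DCC, DMAP (20 mol%), CH2Cl2, 0 °C to rt
Reagents that add atoms: 3-methylbut-2-enoic acid (23), CC(C)=CC(=O)O
Why: Steglich esterification acylates the secondary alcohol with retention at C1 and avoids the amine-base conditions that deconjugate senecioyl chloride.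

Step 16
Reactants: 24 senecioate with terminal allyl group; 25 2-methylbut-3-en-2-ol
Product: 26 (1R,2Z,4S,6E)-1-[(2R,3S)-3-{4-[(tert-butyldimethylsilyl)oxy]butyl}-2-methyloxiran-2-yl]-4-{2-[(tert-butyldiphenylsilyl)oxy]ethyl}-8-hydroxy-4,8-dimethylnona-2,6-dien-1-yl 3-methylbut-2-enoate
Conditions: RuCl2(H2IMes)(=CH-C6H4-2-O-i-Pr) (second-generation Hoveyda–Grubbs catalyst, 5 mol%), 25 (8 equiv), CH2Cl2, 40 °C
Reagents that add atoms: 2-methylbut-3-en-2-ol (25), CC(C)(O)C=C
Why: Olefin cross-metathesis of the terminal allyl group with the bulky tertiary allylic alcohol should give the E-alkene, while the hindered Z-alkene and the trisubstituted enoate stay out of the reaction.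

Step 17
Reactants: 26 bis-silyl ether
Product: 27 (1R,2Z,4S,6E)-8-hydroxy-1-[(2R,3S)-3-(4-hydroxybutyl)-2-methyloxiran-2-yl]-4-(2-hydroxyethyl)-4,8-dimethylnona-2,6-dien-1-yl 3-methylbut-2-enoate
Conditions: Bu4NF, AcOH (1:1), THF, rt to 40 °C
Reagents that add atoms: none
Why: Buffered fluoride desilylation cleaves both silyl ethers in one operation without touching the ester or the epoxide.

Step 18
Reactants: 27 triol
Product: 28 (1R,2Z,4S,6E)-8-hydroxy-4,8-dimethyl-1-[(2R,3S)-2-methyl-3-(4-oxobutyl)oxiran-2-yl]-4-(2-oxoethyl)nona-2,6-dien-1-yl 3-methylbut-2-enoate (C6,C12-dialdehyde)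
Conditions: Dess–Martin periodinane (3 equiv), NaHCO3, CH2Cl2, 0 °C to rt; filtered and used at once
Reagents that add atoms: none
Why: Dess–Martin oxidation converts both primary alcohols into aldehydes; the tertiary alcohol cannot be oxidised and the buffer protects the epoxide.

Step 19
Reactants: 28 C6,C12-dialdehyde
Product: 30 (1R,2R,3Z,5S,7E,11S)-8-formyl-5-[(2E)-4-hydroxy-4-methylpent-2-en-1-yl]-1,5-dimethyl-12-oxabicyclo[9.1.0]dodeca-3,7-dien-2-yl 3-methylbut-2-enoate (target), via aldol adduct 29 (not isolated)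
Conditions: Bn2NH·CF3CO2H (dibenzylammonium trifluoroacetate, 1 equiv), 4 Å molecular sieves, toluene, 50 °C; 28 added by syringe pump over 12 h to a final 1 mM
Reagents that add atoms: none
Why: Proposed new method: the secondary ammonium salt condenses reversibly with both aldehydes; the enamine of the C12 aldehyde, nucleophilic at unhindered C7, adds to the C6 aldehyde or its iminium ion, and loss of water from the β-hydroxy iminium ion gives the conjugated enal, so the reversible aldol stage is drained into the product. The closest known reaction types are amine-salt-mediated condensations of dialdehydes to five- and six-membered cycloalkene carbaldehydes and macro-aldol closures with ketone or ester enolates; an aldehyde–aldehyde case at ring size 11 has not been shown. The ring closes in the 11-(enolexo)-exo-trig mode, with the enamine double bond C7=C12 outside the new ring and the C6 carbonyl oxygen exocyclic. No stereocentre is formed; the alkene geometry is under thermodynamic control through reversible iminium and dienamine formation, and the E-enal (formyl trans to C5, so C5 and C8 cis on the ring) is the expected stable isomer, to which any Z-enal should equilibrate under the same salt. The step needs C7 and not C5 as donor, and ring closure in place of oligomerisation: quaternary C4 makes the C5 enamine carbon neopentyl, while slow addition to high dilution and the turn elements already in the chain (Z-alkene, trans-epoxide) favour cyclisation. The weakly acidic, weakly nucleophilic dibenzylammonium salt should leave the epoxide, the senecioate and the tertiary alcohol intact.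

**Compound list**

1 | 3-methyloxolan-2-one (α-methyl-γ-butyrolactone, racemic) | CC1CCOC1=O | starting material
2 | prop-2-en-1-yl carbonochloridate (allyl chloroformate) | C=CCOC(=O)Cl | starting material
3 | lithium enolate of 1 | CC1=C(O[Li])OCC1 | intermediate (not isolated)
4 | prop-2-en-1-yl 3-methyl-2-oxooxolane-3-carboxylate (racemic) | C=CCOC(=O)C1(C)CCOC1=O | intermediate
5 | (3S)-3-methyl-3-(prop-2-en-1-yl)oxolan-2-one | O=C1OCC[C@]1(C)CC=C | intermediate
6 | (3S)-3-methyl-3-(prop-2-en-1-yl)oxolan-2-ol (both C2 epimers) | OC1OCC[C@]1(C)CC=C | intermediate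
7 | dimethyl (1-diazo-2-oxopropyl)phosphonate | CC(=O)C(=[N+]=[N-])P(=O)(OC)OC | starting material
8 | (3S)-3-ethynyl-3-methylhex-5-en-1-ol | OCC[C@](C)(CC=C)C#C | intermediate
9 | tert-butyl{[(3S)-3-ethynyl-3-methylhex-5-en-1-yl]oxy}diphenylsilane | CC(C)(C)[Si](c1ccccc1)(c1ccccc1)OCC[C@](C)(CC=C)C#C | intermediate
10 | pentane-1,5-diol | OCCCCCO | starting material
11 | 5-[(tert-butyldimethylsilyl)oxy]pentan-1-ol | OCCCCCO[Si](C)(C)C(C)(C)C | intermediate
12 | ethyl 2-(triphenyl-λ5-phosphanylidene)propanoate | CCOC(=O)C(C)=P(c1ccccc1)(c1ccccc1)c1ccccc1 | starting material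
13 | 5-[(tert-butyldimethylsilyl)oxy]pentanal | O=CCCCCO[Si](C)(C)C(C)(C)C | intermediate (not isolated)
14 | ethyl (2E)-7-[(tert-butyldimethylsilyl)oxy]-2-methylhept-2-enoate | CCOC(=O)/C(C)=C/CCCCO[Si](C)(C)C(C)(C)C | intermediate
15 | (2E)-7-[(tert-butyldimethylsilyl)oxy]-2-methylhept-2-en-1-ol | OC/C(C)=C/CCCCO[Si](C)(C)C(C)(C)C | intermediate
16 | [(2S,3S)-3-{4-[(tert-butyldimethylsilyl)oxy]butyl}-2-methyloxiran-2-yl]methanol | OC[C@]1(C)O[C@H]1CCCCO[Si](C)(C)C(C)(C)C | intermediate
17 | (2R,3S)-3-{4-[(tert-butyldimethylsilyl)oxy]butyl}-2-methyloxirane-2-carbaldehyde | O=C[C@]1(C)O[C@H]1CCCCO[Si](C)(C)C(C)(C)C | intermediate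
18 | lithium acetylide of 9 | CC(C)(C)[Si](c1ccccc1)(c1ccccc1)OCC[C@](C)(CC=C)C#C[Li] | intermediate (not isolated)
19 | (4S)-1-[(2S,3S)-3-{4-[(tert-butyldimethylsilyl)oxy]butyl}-2-methyloxiran-2-yl]-4-{2-[(tert-butyldiphenylsilyl)oxy]ethyl}-4-methylhept-6-en-2-yn-1-ol (both C1 epimers) | CC(C)(C)[Si](c1ccccc1)(c1ccccc1)OCC[C@](C)(CC=C)C#CC(O)[C@]1(C)O[C@H]1CCCCO[Si](C)(C)C(C)(C)C | intermediate
20 | (4S)-1-[(2R,3S)-3-{4-[(tert-butyldimethylsilyl)oxy]butyl}-2-methyloxiran-2-yl]-4-{2-[(tert-butyldiphenylsilyl)oxy]ethyl}-4-methylhept-6-en-2-yn-1-one | CC(C)(C)[Si](c1ccccc1)(c1ccccc1)OCC[C@](C)(CC=C)C#CC(=O)[C@]1(C)O[C@H]1CCCCO[Si](C)(C)C(C)(C)C | intermediate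
21 | (1R,4S)-1-[(2S,3S)-3-{4-[(tert-butyldimethylsilyl)oxy]butyl}-2-methyloxiran-2-yl]-4-{2-[(tert-butyldiphenylsilyl)oxy]ethyl}-4-methylhept-6-en-2-yn-1-ol | CC(C)(C)[Si](c1ccccc1)(c1ccccc1)OCC[C@](C)(CC=C)C#C[C@@H](O)[C@]1(C)O[C@H]1CCCCO[Si](C)(C)C(C)(C)C | intermediate
22 | (1R,2Z,4S)-1-[(2S,3S)-3-{4-[(tert-butyldimethylsilyl)oxy]butyl}-2-methyloxiran-2-yl]-4-{2-[(tert-butyldiphenylsilyl)oxy]ethyl}-4-methylhepta-2,6-dien-1-ol | CC(C)(C)[Si](c1ccccc1)(c1ccccc1)OCC[C@](C)(CC=C)/C=C\[C@@H](O)[C@]1(C)O[C@H]1CCCCO[Si](C)(C)C(C)(C)C | intermediate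
23 | 3-methylbut-2-enoic acid | CC(C)=CC(=O)O | starting material
24 | (1R,2Z,4S)-1-[(2R,3S)-3-{4-[(tert-butyldimethylsilyl)oxy]butyl}-2-methyloxiran-2-yl]-4-{2-[(tert-butyldiphenylsilyl)oxy]ethyl}-4-methylhepta-2,6-dien-1-yl 3-methylbut-2-enoate | CC(C)(C)[Si](c1ccccc1)(c1ccccc1)OCC[C@](C)(CC=C)/C=C\[C@@H](OC(=O)C=C(C)C)[C@]1(C)O[C@H]1CCCCO[Si](C)(C)C(C)(C)C | intermediate
25 | 2-methylbut-3-en-2-ol | CC(C)(O)C=C | starting material
26 | (1R,2Z,4S,6E)-1-[(2R,3S)-3-{4-[(tert-butyldimethylsilyl)oxy]butyl}-2-methyloxiran-2-yl]-4-{2-[(tert-butyldiphenylsilyl)oxy]ethyl}-8-hydroxy-4,8-dimethylnona-2,6-dien-1-yl 3-methylbut-2-enoate | CC(C)(C)[Si](c1ccccc1)(c1ccccc1)OCC[C@](C)(C/C=C/C(C)(C)O)/C=C\[C@@H](OC(=O)C=C(C)C)[C@]1(C)O[C@H]1CCCCO[Si](C)(C)C(C)(C)C | intermediate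
27 | (1R,2Z,4S,6E)-8-hydroxy-1-[(2R,3S)-3-(4-hydroxybutyl)-2-methyloxiran-2-yl]-4-(2-hydroxyethyl)-4,8-dimethylnona-2,6-dien-1-yl 3-methylbut-2-enoate | OCC[C@](C)(C/C=C/C(C)(C)O)/C=C\[C@@H](OC(=O)C=C(C)C)[C@]1(C)O[C@H]1CCCCO | intermediate
28 | (1R,2Z,4S,6E)-8-hydroxy-4,8-dimethyl-1-[(2R,3S)-2-methyl-3-(4-oxobutyl)oxiran-2-yl]-4-(2-oxoethyl)nona-2,6-dien-1-yl 3-methylbut-2-enoate | O=CC[C@](C)(C/C=C/C(C)(C)O)/C=C\[C@@H](OC(=O)C=C(C)C)[C@]1(C)O[C@H]1CCCC=O | intermediate
29 | (1R,2R,3Z,5S,11S)-8-formyl-7-hydroxy-5-[(2E)-4-hydroxy-4-methylpent-2-en-1-yl]-1,5-dimethyl-12-oxabicyclo[9.1.0]dodec-3-en-2-yl 3-methylbut-2-enoate (aldol adduct; C7 and C8 of this name undefined) | CC(C)=CC(=O)O[C@@H]1/C=C\[C@@](C)(C/C=C/C(C)(C)O)CC(O)C(C=O)CC[C@@H]2O[C@]21C | intermediate (not isolated)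
30 | (1R,2R,3Z,5S,7E,11S)-8-formyl-5-[(2E)-4-hydroxy-4-methylpent-2-en-1-yl]-1,5-dimethyl-12-oxabicyclo[9.1.0]dodeca-3,7-dien-2-yl 3-methylbut-2-enoate (CNP0164725.3) | CC(C)=CC(=O)O[C@@H]1/C=C\[C@@](C)(C/C=C/C(C)(C)O)C/C=C(/C=O)CC[C@@H]2O[C@]21C | target

**Totals.** Total step count: 19. Longest linear sequence: 14 steps (steps 1–5 or 6–10, then 11–19).

**Steps most likely to fail**

1. Step 19 (proposed new method). What may go wrong: intermolecular aldol oligomerisation outrunning the strained eleven-membered closure, closure through the C5 enamine, or slow opening of the epoxide by the ammonium salt. The fallback is a Wittig macrocyclisation with a stabilised α-formyl phosphorane, which makes C7 the only nucleophilic carbon and uses the two different silyl ethers. It sets out from 26 and comes back at 30. Selective cleavage of the TBS ether beside the TBDPS ether (HF·pyridine, pyridine, THF, 0 °C) gives the C12 alcohol F1. Dess–Martin oxidation gives the C12 aldehyde F2. Amine-catalysed α-chlorination (N-chlorosuccinimide, L-prolinamide cat., CH2Cl2, 0 °C) gives the C7-chloro aldehyde F3 as both C7 epimers. Triphenylphosphine (NaI cat., MeCN, 40 °C) displaces chloride to give the phosphonium chloride F4, and aqueous Na2CO3 converts it into the formyl ylide F5. Bu4NF/AcOH then frees the C6 alcohol to give the hydroxy ylide F6. Dess–Martin oxidation at high dilution gives the ylide aldehyde F7, which is not isolated. It should close by intramolecular Wittig olefination (toluene, 60 °C), E-selective as usual for 2-alkyl-2-formyl ylides, to give 30.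

2. Step 2. What may go wrong: weak enantioselection when the lactone enolate recombines with the allyl unit, which would leave C4 partly racemic. The fallback is a classical resolution through covalent diastereomers. It sets out from 1 and comes back at 5. Alkylation (LiN(i-Pr)2, allyl bromide, THF, −78 °C) gives the racemic allyl lactone F8. Aminolysis with (S)-1-phenylethylamine and AlMe3 (toluene, 80 °C) gives the (2S)-hydroxy amide F9 and the (2R)-hydroxy amide F10, which are separated by chromatography or crystallisation. Acid-promoted relactonisation of F9 (aqueous H2SO4, dioxane, 90 °C) releases the amine and gives 5.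

3. Step 13. What may go wrong: loss of facial selectivity at C1, because the catalyst must override the bias of the adjacent epoxide (a possibly mismatched pairing), or slow turnover at the hindered ketone. The fallback is substrate control followed by inversion. It sets out from 20 and comes back at 24. Chelation-controlled reduction with Zn(BH4)2 (Et2O, −20 °C), which favours erythro alcohols from α,β-epoxy ketones, should give the (1S)-propargylic alcohol F11. Mitsunobu esterification with 23 (PPh3, diisopropyl azodicarboxylate, toluene, 0 °C) inverts C1 and installs the ester in one operation, giving the (1R)-propargylic senecioate F12. Semihydrogenation over Pd/CaCO3 poisoned with Pb(OAc)2 (quinoline, EtOAc) then gives 24.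

**Further compounds**

F1 | step 19 | (1R,2Z,4S,6E)-4-{2-[(tert-butyldiphenylsilyl)oxy]ethyl}-8-hydroxy-1-[(2R,3S)-3-(4-hydroxybutyl)-2-methyloxiran-2-yl]-4,8-dimethylnona-2,6-dien-1-yl 3-methylbut-2-enoate | CC(C)(C)[Si](c1ccccc1)(c1ccccc1)OCC[C@](C)(C/C=C/C(C)(C)O)/C=C\[C@@H](OC(=O)C=C(C)C)[C@]1(C)O[C@H]1CCCCO
F2 | step 19 | C12 aldehyde of F1 (4-oxobutyl on the oxirane, C6–O–TBDPS kept) | CC(C)(C)[Si](c1ccccc1)(c1ccccc1)OCC[C@](C)(C/C=C/C(C)(C)O)/C=C\[C@@H](OC(=O)C=C(C)C)[C@]1(C)O[C@H]1CCCC=O
F3 | step 19 | C7-chloro C12 aldehyde (3-chloro-4-oxobutyl on the oxirane, both C7 epimers) | CC(C)(C)[Si](c1ccccc1)(c1ccccc1)OCC[C@](C)(C/C=C/C(C)(C)O)/C=C\[C@@H](OC(=O)C=C(C)C)[C@]1(C)O[C@H]1CCC(Cl)C=O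
F4 | step 19 | (1-formylalkyl)triphenylphosphonium chloride at C7 | CC(C)(C)[Si](c1ccccc1)(c1ccccc1)OCC[C@](C)(C/C=C/C(C)(C)O)/C=C\[C@@H](OC(=O)C=C(C)C)[C@]1(C)O[C@H]1CCC(C=O)[P+](c1ccccc1)(c1ccccc1)c1ccccc1.[Cl-]
F5 | step 19 | C7 formyl ylide, C6–O–TBDPS | CC(C)(C)[Si](c1ccccc1)(c1ccccc1)OCC[C@](C)(C/C=C/C(C)(C)O)/C=C\[C@@H](OC(=O)C=C(C)C)[C@]1(C)O[C@H]1CCC(C=O)=P(c1ccccc1)(c1ccccc1)c1ccccc1
F6 | step 19 | C7 formyl ylide, C6 alcohol | OCC[C@](C)(C/C=C/C(C)(C)O)/C=C\[C@@H](OC(=O)C=C(C)C)[C@]1(C)O[C@H]1CCC(C=O)=P(c1ccccc1)(c1ccccc1)c1ccccc1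
F7 | step 19 | C7 formyl ylide, C6 aldehyde | O=CC[C@](C)(C/C=C/C(C)(C)O)/C=C\[C@@H](OC(=O)C=C(C)C)[C@]1(C)O[C@H]1CCC(C=O)=P(c1ccccc1)(c1ccccc1)c1ccccc1
F8 | step 2 | 3-methyl-3-(prop-2-en-1-yl)oxolan-2-one (racemic) | C=CCC1(C)CCOC1=O
F9 | step 2 | (2S)-2-(2-hydroxyethyl)-2-methyl-N-[(1S)-1-phenylethyl]pent-4-enamide | OCC[C@](C)(CC=C)C(=O)N[C@@H](C)c1ccccc1
F10 | step 2 | (2R)-2-(2-hydroxyethyl)-2-methyl-N-[(1S)-1-phenylethyl]pent-4-enamide | OCC[C@@](C)(CC=C)C(=O)N[C@@H](C)c1ccccc1
F11 | step 13 | (1S,4S)-1-[(2S,3S)-3-{4-[(tert-butyldimethylsilyl)oxy]butyl}-2-methyloxiran-2-yl]-4-{2-[(tert-butyldiphenylsilyl)oxy]ethyl}-4-methylhept-6-en-2-yn-1-ol | CC(C)(C)[Si](c1ccccc1)(c1ccccc1)OCC[C@](C)(CC=C)C#C[C@H](O)[C@]1(C)O[C@H]1CCCCO[Si](C)(C)C(C)(C)C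
F12 | step 13 | (1R,4S)-1-[(2R,3S)-3-{4-[(tert-butyldimethylsilyl)oxy]butyl}-2-methyloxiran-2-yl]-4-{2-[(tert-butyldiphenylsilyl)oxy]ethyl}-4-methylhept-6-en-2-yn-1-yl 3-methylbut-2-enoate | CC(C)(C)[Si](c1ccccc1)(c1ccccc1)OCC[C@](C)(CC=C)C#C[C@@H](OC(=O)C=C(C)C)[C@]1(C)O[C@H]1CCCCO[Si](C)(C)C(C)(C)C
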